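**Plan**

- Retrosynthesis: the C5–prenyl bond is cut first (aromatic Claisen shift from O4), the C3 formyl group is taken back to C3–CH2OMe, the furan is opened at O1–C2 and C3–CH2 to a diaryl alkyne, and the two aryl–C(sp) bonds are cut last (Sonogashira couplings).
- Enabling feature: the formyl carbon sits on C3, the second ring atom from the furan oxygen O1 (O1–C2–C3). A methoxymethyl group on that oxygen can therefore pass to C3 while O1 adds to C2 of an ortho-alkynyl aryl ether. Ring A of the precursor carries the same acetal on both oxygens ortho to the alkyne, so either one closes to the same benzofuran.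
- Forward: the ring A iodide and the ring B alkyne are joined through the two-carbon alkyne unit, and the furan (the only ring formed) closes in step 7. The CH2OMe group is then oxidised to CHO, and the prenyl group is passed from O4 to C5 before the last silyl ether is removed.
- Stereochemistry: the target has no stereocentre and no stereogenic double bond, so nothing has to be set.

Key step: step 7

Remark: benzofuran numbering O1, C2, C3, C3a, C4–C7, C7a is used; ring A is the benzo ring and ring B the 2-aryl group. Catalyst-bound species and ionic transients are treated as mechanism, while the discrete in-flask intermediates 3, 5, 14 and 20 are numbered. All reagents named are taken to be commercial.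

**Route**

Step 1
Reactants: 1 5-methoxyresorcinol; 2 chloromethyl methyl ether
Product: 4 1-methoxy-3,5-bis(methoxymethoxy)benzene, via monoether 3 (not isolated)
Conditions: MOMCl (2.4 equiv), i-Pr2NEt, DCM, 0 °C to rt
Reagents that add atoms: chloromethyl methyl ether (second equivalent), COCCl
Why: Two successive Williamson-type O-alkylations by the highly reactive α-chloro ether, the first giving monoether 3 and the second equivalent capping the remaining phenol, should give the bis-acetal, which later serves as directing group, protecting group and migrating group.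

Step 2
Reactants: 4 1-methoxy-3,5-bis(methoxymethoxy)benzene
Product: 6 2-iodo-5-methoxy-1,3-bis(methoxymethoxy)benzene, via aryllithium 5 (not isolated)
Conditions: n-BuLi, THF, 0 °C; then I2, −78 °C to rt
Reagents that add atoms: iodine, II
Why: Directed ortho-metalation should take place at the carbon flanked by the two chelating methoxymethoxy groups in preference to the positions next to the methoxy group, and the aryllithium is then iodinated by I2.

Step 3
Reactants: 7 4-bromo-3-methoxyphenol
Product: 8 (4-bromo-3-methoxyphenoxy)triisopropylsilane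
Conditions: TIPSCl, imidazole, DMF, rt
Reagents that add atoms: chlorotriisopropylsilane, CC(C)[Si](Cl)(C(C)C)C(C)C
Why: Imidazole-promoted silylation of a phenol gives a bulky silyl ether that should withstand amine bases, the platinum catalyst, DDQ and dilute aqueous acid and is removed by fluoride at the end.

Step 4
Reactants: 8 (4-bromo-3-methoxyphenoxy)triisopropylsilane; 9 trimethylsilylacetylene
Product: 10 trimethyl{[2-methoxy-4-(triisopropylsilyloxy)phenyl]ethynyl}silane
Conditions: PdCl2(PhCN)2 (cat.), t-Bu3P·HBF4 (cat.), CuI (cat.), i-Pr2NH, dioxane, rt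
Reagents that add atoms: none
Why: Sonogashira coupling, in which the electron-rich t-Bu3P-ligated zerovalent palladium formed in situ should insert into the deactivated aryl bromide at room temperature while the cheap alkyne is used in excess.

Step 5
Reactants: 10 trimethyl{[2-methoxy-4-(triisopropylsilyloxy)phenyl]ethynyl}silane
Product: 11 (4-ethynyl-3-methoxyphenoxy)triisopropylsilane
Conditions: K2CO3 (0.2 equiv), MeOH–THF, 0 °C, short reaction time
Reagents that add atoms: none
Why: Base-catalysed methanolysis of the C(sp)–Si bond (protiodesilylation) should be far faster than attack on the hindered aryl triisopropylsilyl ether when the carbonate is catalytic and the temperature low.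

Step 6
Reactants: 6 2-iodo-5-methoxy-1,3-bis(methoxymethoxy)benzene; 11 (4-ethynyl-3-methoxyphenoxy)triisopropylsilane
Product: 12 2-{[2-methoxy-4-(triisopropylsilyloxy)phenyl]ethynyl}-5-methoxy-1,3-bis(methoxymethoxy)benzene
Conditions: PdCl2(PPh3)2 (cat.), CuI (cat.), Et3N–DMF, 60 °C, degassed
Reagents that add atoms: none
Why: Sonogashira coupling of an aryl iodide, whose weak C–I bond should compensate for the electron-rich, doubly ortho-substituted ring, under amine base that leaves the acetals and the silyl ether untouched.

Step 7
Reactants: 12 2-{[2-methoxy-4-(triisopropylsilyloxy)phenyl]ethynyl}-5-methoxy-1,3-bis(methoxymethoxy)benzene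
Product: 13 6-methoxy-3-(methoxymethyl)-4-(methoxymethoxy)-2-[2-methoxy-4-(triisopropylsilyloxy)phenyl]benzofuran
Conditions: PtCl2 (5 mol%), CO (1 atm), dry toluene, 80 °C
Reagents that add atoms: none
Why: PtCl2 (divalent platinum, made more electrophilic by the CO ligand) coordinates the alkyne of 12, a methoxymethyl ether oxygen of ring A attacks the alkyne carbon bearing ring B anti to the metal to form O1–C2, and the resulting vinylplatinum oxonium ion expels MeOCH2+, which is captured by the platinum-bearing carbon to form C3–CH2OMe and release the catalyst. The closest known reaction type is the PtCl2-catalysed carboalkoxylation of ortho-alkynylaryl ethers and acetals, in which the group on oxygen undergoes a 1,3-shift to C3 of the new benzofuran. The furan ring closes in the 5-endo-dig mode, and no stereocentre is created. Two selectivities are needed: closure through a ring A oxygen and not through the ortho methoxy group of ring B, and C–C bond formation at C3 in place of protodeplatination. The first should follow because oxygen attack is reversible and only an acetal-type substituent can leave as a stabilised oxocarbenium ion, a methyl group having no such exit; the second is favoured by dry, acid-free toluene, which leaves the oxocarbenium ion as the only electrophile near the vinyl–platinum bond. Since the two methoxymethyl ethers flank the alkyne symmetrically, either closes to the same product 13, and the one that remains protects O4.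

Step 8
Reactants: 13 6-methoxy-3-(methoxymethyl)-4-(methoxymethoxy)-2-[2-methoxy-4-(triisopropylsilyloxy)phenyl]benzofuran
Product: 15 6-methoxy-4-(methoxymethoxy)-2-[2-methoxy-4-(triisopropylsilyloxy)phenyl]benzofuran-3-carbaldehyde, via methyl hemiacetal 14 (not isolated)
Conditions: DDQ (1.3 equiv), DCM–pH 7 aqueous buffer, 0 °C to rt
Reagents that add atoms: water, O
Why: DDQ oxidation of an activated heterobenzylic ether by hydride abstraction, the mechanism of 4-methoxybenzyl ether cleavage, should give a cation stabilised by its own methoxy oxygen and, through C2, by O1 and the aryl group, which takes up water and loses methanol to leave an aldehyde that resists further oxidation.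

Step 9
Reactants: 15 6-methoxy-4-(methoxymethoxy)-2-[2-methoxy-4-(triisopropylsilyloxy)phenyl]benzofuran-3-carbaldehyde
Product: 16 4-hydroxy-6-methoxy-2-[2-methoxy-4-(triisopropylsilyloxy)phenyl]benzofuran-3-carbaldehyde
Conditions: 2 M aq. HCl, THF, 40 °C
Reagents that add atoms: none
Why: Acid-catalysed acetal hydrolysis should cleave the methoxymethyl ether to the phenol, formaldehyde and methanol under conditions that spare the far more acid-stable aryl triisopropylsilyl and methyl ethers, the freed phenol being held by a hydrogen bond to the C3 formyl group.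

Step 10
Reactants: 16 4-hydroxy-6-methoxy-2-[2-methoxy-4-(triisopropylsilyloxy)phenyl]benzofuran-3-carbaldehyde; 17 3-chloro-3-methylbut-1-yne
Product: 18 6-methoxy-2-[2-methoxy-4-(triisopropylsilyloxy)phenyl]-4-[(2-methylbut-3-yn-2-yl)oxy]benzofuran-3-carbaldehyde
Conditions: DBU, CuCl2 (cat.), MeCN, 0 °C to rt
Reagents that add atoms: none
Why: Copper-catalysed propargylic etherification of a phenol, which proceeds through a copper acetylide-derived electrophile, should build the hindered tertiary aryl ether under mild base where a direct SN2 reaction at a tertiary carbon would fail.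

Step 11
Reactants: 18 6-methoxy-2-[2-methoxy-4-(triisopropylsilyloxy)phenyl]-4-[(2-methylbut-3-yn-2-yl)oxy]benzofuran-3-carbaldehyde
Product: 19 6-methoxy-2-[2-methoxy-4-(triisopropylsilyloxy)phenyl]-4-[(2-methylbut-3-en-2-yl)oxy]benzofuran-3-carbaldehyde
Conditions: H2 (1 atm), Pd/CaCO3 poisoned with Pb(OAc)2, quinoline, EtOAc, rt
Reagents that add atoms: none
Why: Lindlar semihydrogenation should reduce the terminal alkyne to the alkene and stop there, the poisoned palladium surface leaving the aldehyde, the aryl ethers and the silyl ether unreduced.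

Step 12
Reactants: 19 6-methoxy-2-[2-methoxy-4-(triisopropylsilyloxy)phenyl]-4-[(2-methylbut-3-en-2-yl)oxy]benzofuran-3-carbaldehyde
Product: 21 4-hydroxy-6-methoxy-2-[2-methoxy-4-(triisopropylsilyloxy)phenyl]-5-(3-methylbut-2-enyl)benzofuran-3-carbaldehyde, via cyclohexadienone 20 (not isolated)
Conditions: PhNEt2, 120 °C
Reagents that add atoms: none
Why: Aromatic Claisen rearrangement, a [3,3]-sigmatropic shift accelerated by the gem-dimethyl group, should bond the terminal alkene carbon to C5, the only ortho carbon bearing hydrogen, with allylic transposition to the prenyl group, after which the dienone tautomerises to the phenol.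

Step 13
Reactants: 21 4-hydroxy-6-methoxy-2-[2-methoxy-4-(triisopropylsilyloxy)phenyl]-5-(3-methylbut-2-enyl)benzofuran-3-carbaldehyde
Product: 22 Ebenfuran IV
Conditions: Bu4NF, AcOH, THF, 0 °C
Reagents that add atoms: none
Why: Fluoride-induced desilylation, driven by the strong Si–F bond, should free the ring B phenol while acetic acid buffers the phenoxide so that the aldehyde and the ortho-prenylphenol are not exposed to strong base.

**Compound list**

1 | 5-methoxyresorcinol | COc1cc(O)cc(O)c1 | starting material
2 | chloromethyl methyl ether | COCCl | starting material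
3 | 3-methoxy-5-(methoxymethoxy)phenol (monoether) | COCOc1cc(O)cc(OC)c1 | intermediate (not isolated)
4 | 1-methoxy-3,5-bis(methoxymethoxy)benzene | COCOc1cc(OC)cc(OCOC)c1 | intermediate
5 | 2-lithio-5-methoxy-1,3-bis(methoxymethoxy)benzene (aryllithium) | [Li]c1c(OCOC)cc(OC)cc1OCOC | intermediate (not isolated)
6 | 2-iodo-5-methoxy-1,3-bis(methoxymethoxy)benzene | COCOc1cc(OC)cc(OCOC)c1I | intermediate
7 | 4-bromo-3-methoxyphenol | COc1cc(O)ccc1Br | starting material
8 | (4-bromo-3-methoxyphenoxy)triisopropylsilane | COc1cc(O[Si](C(C)C)(C(C)C)C(C)C)ccc1Br | intermediate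
9 | trimethylsilylacetylene | C#C[Si](C)(C)C | starting material
10 | trimethyl{[2-methoxy-4-(triisopropylsilyloxy)phenyl]ethynyl}silane | COc1cc(O[Si](C(C)C)(C(C)C)C(C)C)ccc1C#C[Si](C)(C)C | intermediate
11 | (4-ethynyl-3-methoxyphenoxy)triisopropylsilane | COc1cc(O[Si](C(C)C)(C(C)C)C(C)C)ccc1C#C | intermediate
12 | 2-{[2-methoxy-4-(triisopropylsilyloxy)phenyl]ethynyl}-5-methoxy-1,3-bis(methoxymethoxy)benzene | COCOc1cc(OC)cc(OCOC)c1C#Cc1ccc(O[Si](C(C)C)(C(C)C)C(C)C)cc1OC | intermediate
13 | 6-methoxy-3-(methoxymethyl)-4-(methoxymethoxy)-2-[2-methoxy-4-(triisopropylsilyloxy)phenyl]benzofuran | COCc1c(-c2ccc(O[Si](C(C)C)(C(C)C)C(C)C)cc2OC)oc2cc(OC)cc(OCOC)c12 | intermediate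
14 | 3-[hydroxy(methoxy)methyl]-6-methoxy-4-(methoxymethoxy)-2-[2-methoxy-4-(triisopropylsilyloxy)phenyl]benzofuran (methyl hemiacetal, racemic, transient) | COC(O)c1c(-c2ccc(O[Si](C(C)C)(C(C)C)C(C)C)cc2OC)oc2cc(OC)cc(OCOC)c12 | intermediate (not isolated)
15 | 6-methoxy-4-(methoxymethoxy)-2-[2-methoxy-4-(triisopropylsilyloxy)phenyl]benzofuran-3-carbaldehyde | COCOc1cc(OC)cc2oc(-c3ccc(O[Si](C(C)C)(C(C)C)C(C)C)cc3OC)c(C=O)c12 | intermediate
16 | 4-hydroxy-6-methoxy-2-[2-methoxy-4-(triisopropylsilyloxy)phenyl]benzofuran-3-carbaldehyde | COc1cc(O)c2c(C=O)c(-c3ccc(O[Si](C(C)C)(C(C)C)C(C)C)cc3OC)oc2c1 | intermediate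
17 | 3-chloro-3-methylbut-1-yne | CC(C)(Cl)C#C | starting material
18 | 6-methoxy-2-[2-methoxy-4-(triisopropylsilyloxy)phenyl]-4-[(2-methylbut-3-yn-2-yl)oxy]benzofuran-3-carbaldehyde | COc1cc(OC(C)(C)C#C)c2c(C=O)c(-c3ccc(O[Si](C(C)C)(C(C)C)C(C)C)cc3OC)oc2c1 | intermediate
19 | 6-methoxy-2-[2-methoxy-4-(triisopropylsilyloxy)phenyl]-4-[(2-methylbut-3-en-2-yl)oxy]benzofuran-3-carbaldehyde | COc1cc(OC(C)(C)C=C)c2c(C=O)c(-c3ccc(O[Si](C(C)C)(C(C)C)C(C)C)cc3OC)oc2c1 | intermediate
20 | 6-methoxy-2-[2-methoxy-4-(triisopropylsilyloxy)phenyl]-5-(3-methylbut-2-enyl)-4-oxo-4,5-dihydrobenzofuran-3-carbaldehyde (cyclohexadienone, racemic, transient) | O=C1C(CC=C(C)C)C(OC)=CC2=C1C(C=O)=C(c3ccc(O[Si](C(C)C)(C(C)C)C(C)C)cc3OC)O2 | intermediate (not isolated)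
21 | 4-hydroxy-6-methoxy-2-[2-methoxy-4-(triisopropylsilyloxy)phenyl]-5-(3-methylbut-2-enyl)benzofuran-3-carbaldehyde | COc1cc(O[Si](C(C)C)(C(C)C)C(C)C)ccc1-c1oc2cc(OC)c(CC=C(C)C)c(O)c2c1C=O | intermediate
22 | Ebenfuran IV, 4-hydroxy-2-(4-hydroxy-2-methoxyphenyl)-6-methoxy-5-(3-methylbut-2-enyl)benzofuran-3-carbaldehyde (achiral) | COc1cc(O)ccc1-c1oc2cc(OC)c(CC=C(C)C)c(O)c2c1C=O | target

**Summary**

Total step count: 13.
Longest linear sequence: 11 steps, from 4-bromo-3-methoxyphenol 7 through steps 3–13. The ring A branch, steps 1–2, joins at step 6.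

Steps most likely to fail:

1. Step 7. The vinylplatinum intermediate may be protonated before the methoxymethyl cation is captured, which would give a benzofuran with no carbon on C3, or the very electron-rich, doubly ortho-substituted alkyne may bind the catalyst without turning over. The fallback closes the same furan by known palladium chemistry and brings the C3 carbon in from CO.
   - Setting out from 12, aqueous HCl in THF would remove both methoxymethyl groups to give 5-methoxy-2-{[2-methoxy-4-(triisopropylsilyloxy)phenyl]ethynyl}benzene-1,3-diol F1.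
   - Oxidative methoxycarbonylative cyclisation (PdCl2 cat., CuCl2, NaOAc, CO, MeOH, rt) would form O1–C2 through either of the equivalent phenols and give methyl 4-hydroxy-6-methoxy-2-[2-methoxy-4-(triisopropylsilyloxy)phenyl]benzofuran-3-carboxylate F2.
   - Reduction with i-Bu2AlH in DCM at −78 °C would give 3-(hydroxymethyl)-6-methoxy-2-[2-methoxy-4-(triisopropylsilyloxy)phenyl]benzofuran-4-ol F3.
   - MnO2 in DCM would oxidise the heterobenzylic alcohol to aldehyde 16, where the route is rejoined.

2. Step 10. Ether formation at a tertiary carbon on a phenol that is hindered and hydrogen-bonded to the neighbouring formyl group may be too slow, so that the chloroalkyne is consumed by elimination and oligomerisation. The fallback uses a primary allylic electrophile and moves the group to carbon afterwards.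
   - Setting out from 16, prenyl bromide and K2CO3 in DMF would give 6-methoxy-2-[2-methoxy-4-(triisopropylsilyloxy)phenyl]-4-(3-methylbut-2-enyloxy)benzofuran-3-carbaldehyde F4.
   - Montmorillonite K10 clay in DCM at 0 °C would promote the 1,3-shift of the prenyl group from O4 to the ortho carbon C5 and give 21 directly; any C7 isomer would be separated.

3. Step 12. On heating, the tertiary allyl ether may ionise and lose isoprene, returning phenol 16, or the ortho-prenylphenol formed may add its hydroxyl group across the alkene to give a chroman. The fallback uses an allyl group that cannot ionise and completes the prenyl group by metathesis.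
   - Setting out from 16, allyl bromide and K2CO3 in acetone would give 4-(allyloxy)-6-methoxy-2-[2-methoxy-4-(triisopropylsilyloxy)phenyl]benzofuran-3-carbaldehyde F5.
   - Claisen rearrangement in PhNEt2 at 190 °C would give 5-allyl-4-hydroxy-6-methoxy-2-[2-methoxy-4-(triisopropylsilyloxy)phenyl]benzofuran-3-carbaldehyde F6.
   - Cross-metathesis with 2-methylbut-2-ene and the second-generation Grubbs catalyst (H2IMes)(PCy3)Cl2Ru=CHPh in DCM at 40 °C would give 21.

**Further compounds**

F1 | step 7 | 5-methoxy-2-{[2-methoxy-4-(triisopropylsilyloxy)phenyl]ethynyl}benzene-1,3-diol | COc1cc(O)c(C#Cc2ccc(O[Si](C(C)C)(C(C)C)C(C)C)cc2OC)c(O)c1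
F2 | step 7 | methyl 4-hydroxy-6-methoxy-2-[2-methoxy-4-(triisopropylsilyloxy)phenyl]benzofuran-3-carboxylate | COC(=O)c1c(-c2ccc(O[Si](C(C)C)(C(C)C)C(C)C)cc2OC)oc2cc(OC)cc(O)c12
F3 | step 7 | 3-(hydroxymethyl)-6-methoxy-2-[2-methoxy-4-(triisopropylsilyloxy)phenyl]benzofuran-4-ol | OCc1c(-c2ccc(O[Si](C(C)C)(C(C)C)C(C)C)cc2OC)oc2cc(OC)cc(O)c12
F4 | step 10 | 6-methoxy-2-[2-methoxy-4-(triisopropylsilyloxy)phenyl]-4-(3-methylbut-2-enyloxy)benzofuran-3-carbaldehyde | COc1cc(OCC=C(C)C)c2c(C=O)c(-c3ccc(O[Si](C(C)C)(C(C)C)C(C)C)cc3OC)oc2c1
F5 | step 12 | 4-(allyloxy)-6-methoxy-2-[2-methoxy-4-(triisopropylsilyloxy)phenyl]benzofuran-3-carbaldehyde | C=CCOc1cc(OC)cc2oc(-c3ccc(O[Si](C(C)C)(C(C)C)C(C)C)cc3OC)c(C=O)c12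
F6 | step 12 | 5-allyl-4-hydroxy-6-methoxy-2-[2-methoxy-4-(triisopropylsilyloxy)phenyl]benzofuran-3-carbaldehyde | C=CCc1c(OC)cc2oc(-c3ccc(O[Si](C(C)C)(C(C)C)C(C)C)cc3OC)c(C=O)c2c1O
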